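**Plan**

1. Numbering: ring A C1 (OMe), C2 (Br), C3 (Me), C4 (Cl), C5 (OH), C6; C7 is the ketone carbon; ring B C1' (bonded to C7), C2' (carries the aldehyde carbon C8), C3' (OH), C4' (H), C5' (OH), C6' (prenyl).
2. Feature used: in ring B, C8 on C2' is ortho to the C3' oxygen, para to the C5' oxygen and next to the carbon-substituted C1'. The chain C8–C2'–C3'–C4'–C5'–C6'–C1' thus carries oxygen on alternate carbons like an aldol-folded polyketide, and ring B can be closed by joining C2' to C1'.
3. Cuts, in retrosynthetic order: C7/C8 redox and acetal removal; C1'–C2' (aldol aromatisation of a diketo-dioxinone); C6'–C1' (Claisen union of a keto-dioxinone dianion with a ring A α-silyloxy ester); C4'–C5' (acylation of the dioxinone enolate); C2–Br, C6–C7 (aryllithium plus ethyl glyoxylate) and C4–Cl on 3-methoxy-5-methylphenol.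
4. Forward: ring A is bought and decorated (Cl, then C7, then Br), the seven-carbon chain is joined to it at C6'–C1', and ring B is closed. C8 is then reduced, C7 and C8 are oxidised in one operation, and the three acetal ethers are hydrolysed.
5. Stereochemistry: the target has no stereocenter and no stereogenic alkene; C7 is carried as a racemic silyl-protected carbinol and ends as the ketone.

Key step: step 8

Remark: ArA stands for the ring A group 3-bromo-5-chloro-2-methoxy-6-(methoxymethoxy)-4-methylphenyl (bonded through C6). Chiral intermediates are assumed to be used as racemates and, where two stereocenters are present (15, 16), as mixtures of diastereomers and keto–enol tautomers.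

**Route**

Step 1
Reactants: 1 3-methoxy-5-methylphenol
Product: 2 2-chloro-5-methoxy-3-methylphenol
Conditions: SO2Cl2 (1.0 equiv), i-Bu2NH (cat.), toluene, 0 → 23 °C
Reagents that add atoms: sulfuryl chloride, O=S(=O)(Cl)Cl
Why: Electrophilic aromatic chlorination in which the secondary amine turns SO2Cl2 into a hydrogen-bonded N-chloroammonium donor that delivers chlorine ortho to the phenol, and of the two ortho sites the one para to the methoxy group (future C4) is the more nucleophilic, so this isomer should predominate and minor regioisomers can be removed here by chromatography.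

Step 2
Reactants: 2 2-chloro-5-methoxy-3-methylphenol
Product: 3 2-chloro-5-methoxy-1-(methoxymethoxy)-3-methylbenzene
Conditions: MOMCl, i-Pr2NEt, CH2Cl2, 0 → 23 °C
Reagents that add atoms: chloromethyl methyl ether, COCCl
Why: Williamson-type O-alkylation of the phenol by an α-chloro ether under amine base, installing the acetal ether that directs the lithiation of the next step and withstands every basic and hydridic step that follows.

Step 3
Reactants: 3 2-chloro-5-methoxy-1-(methoxymethoxy)-3-methylbenzene; 4 ethyl glyoxylate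
Product: 6 racemic ethyl 2-[3-chloro-6-methoxy-2-(methoxymethoxy)-4-methylphenyl]-2-hydroxyacetate, via aryllithium 5 (not isolated)
Conditions: n-BuLi, THF, 0 °C; then added to 4 (freshly distilled, 2 equiv), THF, −78 °C; aq. NH4Cl
Reagents that add atoms: none
Why: Directed ortho-metalation at the one ring position flanked by two oxygen donors (future C6), followed by 1,2-addition of aryllithium 5 to the aldehyde of ethyl glyoxylate, which is far more electrophilic than its ester group; the aryl chloride is inert to n-BuLi and is not ortho to the carbanion, so no aryne can arise, and the new C7 stereocenter is formed without control because it is oxidised to the ketone later.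

Step 4
Reactants: 6 racemic ethyl 2-[3-chloro-6-methoxy-2-(methoxymethoxy)-4-methylphenyl]-2-hydroxyacetate
Product: 7 racemic ethyl 2-[3-chloro-6-methoxy-2-(methoxymethoxy)-4-methylphenyl]-2-[(triethylsilyl)oxy]acetate
Conditions: Et3SiCl, imidazole, 4-(dimethylamino)pyridine (cat.), DMF, 23 °C
Reagents that add atoms: chlorotriethylsilane, CC[Si](Cl)(CC)CC
Why: Routine silylation of a secondary α-hydroxy ester with a silyl chloride and imidazole, giving a triethylsilyl ether that masks the C7 hydroxyl against the strong bases ahead and can later be removed by fluoride without touching the acetal ethers.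

Step 5
Reactants: 7 racemic ethyl 2-[3-chloro-6-methoxy-2-(methoxymethoxy)-4-methylphenyl]-2-[(triethylsilyl)oxy]acetate
Product: 8 racemic ethyl 2-ArA-2-[(triethylsilyl)oxy]acetate
Conditions: NBS, MeCN, 0 → 23 °C, dark
Reagents that add atoms: N-bromosuccinimide, O=C1CCC(=O)N1Br
Why: Electrophilic aromatic bromination with NBS in a polar solvent, which has only one ring hydrogen to replace (future C2) and finds it activated by the ortho methoxy, para methoxymethoxy and ortho methyl groups, so that the halogen pattern is fixed without a regiochemical choice.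

Step 6
Reactants: 9 5-methylhex-4-enoic acid; 10 2,2,6-trimethyl-4H-1,3-dioxin-4-one
Product: 13 2,2-dimethyl-6-(6-methyl-2-oxohept-5-en-1-yl)-4H-1,3-dioxin-4-one, via 5-methylhex-4-enoyl chloride 11 (not isolated), via dioxinone lithium dienolate 12 (not isolated)
Conditions: 9, (COCl)2, N,N-dimethylformamide (cat.), CH2Cl2, 0 → 23 °C, evaporate; 10 (2 equiv), LiN(SiMe3)2 (2 equiv), THF, −78 °C, then crude 11, −78 °C; aq. NH4Cl
Reagents that add atoms: none
Why: Acid chloride formation with oxalyl chloride followed by γ-selective C-acylation of the extended lithium enolate of the dioxinone, a standard entry to 6-(2-oxoalkyl)dioxinones that forms the C4'–C5' bond; two equivalents of enolate are used because the product is more acidic than 10.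

Step 7
Reactants: 13 2,2-dimethyl-6-(6-methyl-2-oxohept-5-en-1-yl)-4H-1,3-dioxin-4-one (2.2 equiv); 8 racemic ethyl 2-ArA-2-[(triethylsilyl)oxy]acetate
Product: 15 racemic 6-{5-ArA-3-(3-methylbut-2-en-1-yl)-2,4-dioxo-5-[(triethylsilyl)oxy]pentyl}-2,2-dimethyl-4H-1,3-dioxin-4-one, via dilithium dianion 14 (not isolated)
Conditions: 13, LiN(i-Pr)2 (2.1 equiv per 13), THF, −78 → −40 °C; then 8, −78 → −20 °C; AcOH, −78 °C
Reagents that add atoms: none
Why: Crossed Claisen condensation of a β-dicarbonyl-type dianion with an ester, in which the last-formed and most basic carbanion (C6') of 14 attacks the ester carbonyl of 8, activated by its α-oxygen, to form the C6'–C1' bond; the dianion is taken in excess because the product is deprotonated as it forms, and the new C6' stereocenter is left uncontrolled since it becomes an aromatic carbon in the next step.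

Step 8
Reactants: 15 racemic 6-{5-ArA-3-(3-methylbut-2-en-1-yl)-2,4-dioxo-5-[(triethylsilyl)oxy]pentyl}-2,2-dimethyl-4H-1,3-dioxin-4-one
Product: 17 racemic 5-{ArA[(triethylsilyl)oxy]methyl}-7-hydroxy-2,2-dimethyl-6-(3-methylbut-2-en-1-yl)-4H-1,3-benzodioxin-4-one, via aldol adduct 16 (not isolated)
Conditions: Et3N, CH2Cl2, 23 °C
Reagents that add atoms: none
Why: Et3N reversibly removes a C4' proton, which is α to the C5' ketone and vinylogous to the dioxinone carbonyl C8, and the delocalised anion adds through C2' to the C1' ketone to give aldol adduct 16; loss of water across C1'–C6' (E1cB, the C6' hydrogen being α to C5'=O) and enolisation of the C5' ketone then deliver the aromatic ring as a phenol. The closest known reaction type is the amine-induced aldol aromatisation of 6-(2,4-dioxoalkyl)dioxinones to isopropylidene-protected resorcylates, the laboratory counterpart of aldol folding of a polyketide chain, here with a more crowded acceptor ketone than usual. Ring B closes in a 6-(enolendo)-exo-trig mode, the C2'=C3' enol ether bond of the dioxinone ending inside the new ring and the C1' carbonyl being attacked exo. No stereocenter is created: C1' and C6' become aromatic carbons and C7 stays racemic. The step needs C–C aldol closure instead of Claisen-type acylation or O-cyclisation, and the substrate secures it because C2' and C1' are the only nucleophile and carbonyl placed for a six-membered ring, the dioxinone carbonyl does not act as an acyl donor far below the temperature at which it releases an acylketene, and the C6' prenyl group keeps the 1,3-diketone mainly in the diketo form so that C1' stays electrophilic. The prenyl group and the silyl-protected ring A carbinol ride in on C6' and C1', so ring B is formed pentasubstituted with C8 at the carboxyl level and the C3' oxygen held in the acetonide.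

Step 9
Reactants: 17 racemic 5-{ArA[(triethylsilyl)oxy]methyl}-7-hydroxy-2,2-dimethyl-6-(3-methylbut-2-en-1-yl)-4H-1,3-benzodioxin-4-one
Product: 18 racemic 5-{ArA[(triethylsilyl)oxy]methyl}-7-(methoxymethoxy)-2,2-dimethyl-6-(3-methylbut-2-en-1-yl)-4H-1,3-benzodioxin-4-one
Conditions: MOMCl, i-Pr2NEt, CH2Cl2, 0 → 23 °C
Reagents that add atoms: chloromethyl methyl ether, COCCl
Why: O-Alkylation of the acidic C5' phenol under amine base, done so that the hydride step does not generate a phenoxide para to the lactone carbon, which would slow hydride attack and open a quinone methide path to over-reduction.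

Step 10
Reactants: 18 racemic 5-{ArA[(triethylsilyl)oxy]methyl}-7-(methoxymethoxy)-2,2-dimethyl-6-(3-methylbut-2-en-1-yl)-4H-1,3-benzodioxin-4-one
Product: 19 racemic 3-{ArA[(triethylsilyl)oxy]methyl}-2-(hydroxymethyl)-5-(methoxymethoxy)-4-(3-methylbut-2-en-1-yl)phenol
Conditions: LiAlH4, THF, 0 °C; aq. potassium sodium tartrate
Reagents that add atoms: none
Why: Hydride reduction of an aryl-ester-like lactone, in which the first hydride opens the benzodioxinone with release of acetone and the C3' phenoxide and the second takes the aldehyde to the C8 alcohol, while aryl halides, the silyl ether and the acetal ethers are inert to LiAlH4 at 0 °C.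

Step 11
Reactants: 19 racemic 3-{ArA[(triethylsilyl)oxy]methyl}-2-(hydroxymethyl)-5-(methoxymethoxy)-4-(3-methylbut-2-en-1-yl)phenol
Product: 20 racemic (2-{ArA[(triethylsilyl)oxy]methyl}-4,6-bis(methoxymethoxy)-3-(3-methylbut-2-en-1-yl)phenyl)methanol
Conditions: MOMCl, K2CO3, acetone, 23 °C
Reagents that add atoms: chloromethyl methyl ether, COCCl
Why: Chemoselective Williamson etherification in which K2CO3 deprotonates only the phenol and not the benzylic alcohol, so that the C3' oxygen alone is alkylated and no free phenol remains to react with activated DMSO two steps later.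

Step 12
Reactants: 20 racemic (2-{ArA[(triethylsilyl)oxy]methyl}-4,6-bis(methoxymethoxy)-3-(3-methylbut-2-en-1-yl)phenyl)methanol
Product: 21 racemic ArA[2-(hydroxymethyl)-3,5-bis(methoxymethoxy)-6-(3-methylbut-2-en-1-yl)phenyl]methanol
Conditions: Bu4NF, AcOH, THF, 0 → 23 °C
Reagents that add atoms: none
Why: Fluoride-induced cleavage of the Si–O bond, driven by the strong Si–F bond and buffered with acetic acid, frees the hindered C7 hydroxyl and leaves the acetal ethers, the aryl halides and the prenyl group untouched.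

Step 13
Reactants: 21 racemic ArA[2-(hydroxymethyl)-3,5-bis(methoxymethoxy)-6-(3-methylbut-2-en-1-yl)phenyl]methanol
Product: 23 2-[3-bromo-5-chloro-2-methoxy-6-(methoxymethoxy)-4-methylbenzoyl]-4,6-bis(methoxymethoxy)-3-(3-methylbut-2-en-1-yl)benzaldehyde, via bis(alkoxysulfonium) dichloride 22 (not isolated)
Conditions: (COCl)2, DMSO, CH2Cl2, −78 → −60 °C; then Et3N, −78 → 0 °C
Reagents that add atoms: none
Why: Swern oxidation, chosen because both hydroxyls are converted into alkoxysulfonium ions (22) before any base is added, so that the C7 ketone and the C8 aldehyde appear together on adding Et3N and no hydroxy aldehyde is present that could close to a lactol and be oxidised on to a phthalide, as in the conversion of 1,2-benzenedimethanols into phthalaldehydes.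

Step 14
Reactants: 23 2-[3-bromo-5-chloro-2-methoxy-6-(methoxymethoxy)-4-methylbenzoyl]-4,6-bis(methoxymethoxy)-3-(3-methylbut-2-en-1-yl)benzaldehyde
Product: 24 pestalone H, 2-(3-bromo-5-chloro-6-hydroxy-2-methoxy-4-methylbenzoyl)-4,6-dihydroxy-3-(3-methylbut-2-en-1-yl)benzaldehyde
Conditions: 3 M aq. HCl, THF, 23 → 40 °C; neutral work-up
Reagents that add atoms: none
Why: Acid-catalysed hydrolysis of the three aryl methoxymethyl acetals through oxocarbenium ions, the two ethers ortho to a carbonyl being especially labile, under dilute acid that should spare the prenyl group (whose cyclisation onto the C5' phenol needs stronger acid) and with a base-free work-up because the keto aldehyde is prone to base-induced redox isomerisation to a lactone.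

**Compound list**

1 | 3-methoxy-5-methylphenol | COc1cc(C)cc(O)c1 | starting material
2 | 2-chloro-5-methoxy-3-methylphenol | COc1cc(C)c(Cl)c(O)c1 | intermediate
3 | 2-chloro-5-methoxy-1-(methoxymethoxy)-3-methylbenzene | COCOc1cc(OC)cc(C)c1Cl | intermediate
4 | ethyl glyoxylate (ethyl 2-oxoacetate) | CCOC(=O)C=O | starting material
5 | [3-chloro-6-methoxy-2-(methoxymethoxy)-4-methylphenyl]lithium | [Li]c1c(OC)cc(C)c(Cl)c1OCOC | intermediate
6 | racemic ethyl 2-[3-chloro-6-methoxy-2-(methoxymethoxy)-4-methylphenyl]-2-hydroxyacetate | CCOC(=O)C(O)c1c(OC)cc(C)c(Cl)c1OCOC | intermediate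
7 | racemic ethyl 2-[3-chloro-6-methoxy-2-(methoxymethoxy)-4-methylphenyl]-2-[(triethylsilyl)oxy]acetate | CCOC(=O)C(O[Si](CC)(CC)CC)c1c(OC)cc(C)c(Cl)c1OCOC | intermediate
8 | racemic ethyl 2-[3-bromo-5-chloro-2-methoxy-6-(methoxymethoxy)-4-methylphenyl]-2-[(triethylsilyl)oxy]acetate | CCOC(=O)C(O[Si](CC)(CC)CC)c1c(OC)c(Br)c(C)c(Cl)c1OCOC | intermediate
9 | 5-methylhex-4-enoic acid | CC(C)=CCCC(=O)O | starting material
10 | 2,2,6-trimethyl-4H-1,3-dioxin-4-one | CC1=CC(=O)OC(C)(C)O1 | starting material
11 | 5-methylhex-4-enoyl chloride | CC(C)=CCCC(Cl)=O | intermediate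
12 | lithium 2,2-dimethyl-6-methylidene-6H-1,3-dioxin-4-olate (extended enolate of 10) | C=C1C=C(O[Li])OC(C)(C)O1 | intermediate
13 | 2,2-dimethyl-6-(6-methyl-2-oxohept-5-en-1-yl)-4H-1,3-dioxin-4-one | CC(C)=CCCC(=O)CC1=CC(=O)OC(C)(C)O1 | intermediate
14 | dilithium dianion of 13 (lithium enolate at C5'–C4', lithiated at C6') | [Li]C(CC=C(C)C)C(O[Li])=CC1=CC(=O)OC(C)(C)O1 | intermediate
15 | racemic 6-{5-[3-bromo-5-chloro-2-methoxy-6-(methoxymethoxy)-4-methylphenyl]-3-(3-methylbut-2-en-1-yl)-2,4-dioxo-5-[(triethylsilyl)oxy]pentyl}-2,2-dimethyl-4H-1,3-dioxin-4-one (diastereomer and tautomer mixture) | CC1(C)OC(=O)C=C(CC(=O)C(CC=C(C)C)C(=O)C(O[Si](CC)(CC)CC)c2c(OC)c(Br)c(C)c(Cl)c2OCOC)O1 | intermediate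
16 | 5-{[3-bromo-5-chloro-2-methoxy-6-(methoxymethoxy)-4-methylphenyl][(triethylsilyl)oxy]methyl}-5-hydroxy-2,2-dimethyl-6-(3-methylbut-2-en-1-yl)-5,6-dihydro-4H-1,3-benzodioxine-4,7(8H)-dione (aldol adduct, diastereomer mixture) | CC1(C)OC(=O)C2=C(O1)CC(=O)C(CC=C(C)C)C2(O)C(O[Si](CC)(CC)CC)c1c(OC)c(Br)c(C)c(Cl)c1OCOC | intermediate
17 | racemic 5-{[3-bromo-5-chloro-2-methoxy-6-(methoxymethoxy)-4-methylphenyl][(triethylsilyl)oxy]methyl}-7-hydroxy-2,2-dimethyl-6-(3-methylbut-2-en-1-yl)-4H-1,3-benzodioxin-4-one | CC1(C)Oc2cc(O)c(CC=C(C)C)c(C(O[Si](CC)(CC)CC)c3c(OC)c(Br)c(C)c(Cl)c3OCOC)c2C(=O)O1 | intermediate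
18 | racemic 5-{[3-bromo-5-chloro-2-methoxy-6-(methoxymethoxy)-4-methylphenyl][(triethylsilyl)oxy]methyl}-7-(methoxymethoxy)-2,2-dimethyl-6-(3-methylbut-2-en-1-yl)-4H-1,3-benzodioxin-4-one | CC1(C)Oc2cc(OCOC)c(CC=C(C)C)c(C(O[Si](CC)(CC)CC)c3c(OC)c(Br)c(C)c(Cl)c3OCOC)c2C(=O)O1 | intermediate
19 | racemic 3-{[3-bromo-5-chloro-2-methoxy-6-(methoxymethoxy)-4-methylphenyl][(triethylsilyl)oxy]methyl}-2-(hydroxymethyl)-5-(methoxymethoxy)-4-(3-methylbut-2-en-1-yl)phenol | OCc1c(O)cc(OCOC)c(CC=C(C)C)c1C(O[Si](CC)(CC)CC)c1c(OC)c(Br)c(C)c(Cl)c1OCOC | intermediate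
20 | racemic (2-{[3-bromo-5-chloro-2-methoxy-6-(methoxymethoxy)-4-methylphenyl][(triethylsilyl)oxy]methyl}-4,6-bis(methoxymethoxy)-3-(3-methylbut-2-en-1-yl)phenyl)methanol | OCc1c(OCOC)cc(OCOC)c(CC=C(C)C)c1C(O[Si](CC)(CC)CC)c1c(OC)c(Br)c(C)c(Cl)c1OCOC | intermediate
21 | racemic [3-bromo-5-chloro-2-methoxy-6-(methoxymethoxy)-4-methylphenyl][2-(hydroxymethyl)-3,5-bis(methoxymethoxy)-6-(3-methylbut-2-en-1-yl)phenyl]methanol | OCc1c(OCOC)cc(OCOC)c(CC=C(C)C)c1C(O)c1c(OC)c(Br)c(C)c(Cl)c1OCOC | intermediate
22 | bis(alkoxydimethylsulfonium) dichloride of 21 (both hydroxyl oxygens bonded to a dimethylsulfonium sulfur) | C[S+](C)OCc1c(OCOC)cc(OCOC)c(CC=C(C)C)c1C(O[S+](C)C)c1c(OC)c(Br)c(C)c(Cl)c1OCOC.[Cl-].[Cl-] | intermediate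
23 | 2-[3-bromo-5-chloro-2-methoxy-6-(methoxymethoxy)-4-methylbenzoyl]-4,6-bis(methoxymethoxy)-3-(3-methylbut-2-en-1-yl)benzaldehyde | O=Cc1c(OCOC)cc(OCOC)c(CC=C(C)C)c1C(=O)c1c(OC)c(Br)c(C)c(Cl)c1OCOC | intermediate
24 | pestalone H, 2-(3-bromo-5-chloro-6-hydroxy-2-methoxy-4-methylbenzoyl)-4,6-dihydroxy-3-(3-methylbut-2-en-1-yl)benzaldehyde | COc1c(Br)c(C)c(Cl)c(O)c1C(=O)c1c(C=O)c(O)cc(O)c1CC=C(C)C | target

**Totals and risks**

Total step count: 14.
Longest linear sequence: 13 steps (from 1 through steps 1–5 and 7–14; step 6 is the side branch that makes 13).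

Three steps most likely to fail:

Risk at step 7 (fragment union). Proton transfer from the α-C–H of ester 8 to the dianion, or sluggish addition of the secondary carbanion to the crowded ester carbonyl, would return both partners unchanged. The fallback replaces the acylation by an aldol addition and an oxidation. It sets out from 8: i-Bu2AlH (CH2Cl2, −78 °C) should stop at the aldehyde 2-ArA-2-[(triethylsilyl)oxy]acetaldehyde F1. F1 is added at −78 °C to dianion 14 (made from 13 as in step 7) and should give the β-hydroxy ketone 6-{5-ArA-4-hydroxy-3-(3-methylbut-2-en-1-yl)-2-oxo-5-[(triethylsilyl)oxy]pentyl}-2,2-dimethyl-4H-1,3-dioxin-4-one F2 as a diastereomer mixture. Dess–Martin periodinane (CH2Cl2, NaHCO3, 0 °C) then oxidises the new carbinol, and the route is rejoined at 15.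

Risk at step 8 (ring B closure). Attack of C2' on the crowded C1' carbonyl may be slow, so that O-cyclisation to a pyranone, migration of the silyl group to the aldolate oxygen, or a stalled dehydration compete. The fallback closes the ring from the open-chain ester instead of the dioxinone. It sets out from 15: heating in toluene at 110 °C with excess methanol should fragment the dioxinone (loss of acetone) to an acylketene, trapped as the triketo ester methyl 8-ArA-6-(3-methylbut-2-en-1-yl)-3,5,7-trioxo-8-[(triethylsilyl)oxy]octanoate F3. Its C2' methylene is now a free β-keto ester carbon and should close on C1' with K2CO3 in MeOH, then AcOH, to give the resorcylate methyl 2-{ArA[(triethylsilyl)oxy]methyl}-4,6-dihydroxy-3-(3-methylbut-2-en-1-yl)benzoate F4. Both phenols are etherified (NaH, MOMCl, DMF, 0 °C) to methyl 2-{ArA[(triethylsilyl)oxy]methyl}-4,6-bis(methoxymethoxy)-3-(3-methylbut-2-en-1-yl)benzoate F5. LiAlH4 (THF, 0 °C) reduces the ester, and the route is rejoined at 20; steps 9–11 are then not needed.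

Risk at step 13 (double oxidation). If the hindered C7 hydroxyl is activated more slowly than the C8 hydroxyl, a hydroxy aldehyde forms, closes to a lactol and is oxidised on to a phthalide. The fallback oxidises the two carbons one after the other, C7 first. It sets out from 21: AcCl with 2,4,6-collidine (CH2Cl2, −78 °C) should acetylate only the primary hydroxyl and give {2-[ArA(hydroxy)methyl]-4,6-bis(methoxymethoxy)-3-(3-methylbut-2-en-1-yl)phenyl}methyl acetate F6. Dess–Martin periodinane oxidises the remaining carbinol to the keto acetate [2-(3-bromo-5-chloro-2-methoxy-6-(methoxymethoxy)-4-methylbenzoyl)-4,6-bis(methoxymethoxy)-3-(3-methylbut-2-en-1-yl)phenyl]methyl acetate F7. K2CO3 in MeOH (0 °C) removes the acetate to give the keto alcohol [3-bromo-5-chloro-2-methoxy-6-(methoxymethoxy)-4-methylphenyl][2-(hydroxymethyl)-3,5-bis(methoxymethoxy)-6-(3-methylbut-2-en-1-yl)phenyl]methanone F8, whose cyclic hemiketal form is tertiary and cannot be over-oxidised. MnO2 (CH2Cl2, 23 °C) then oxidises the benzylic alcohol, and the route is rejoined at 23.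

**Further compounds**

F1 | step 7 | racemic 2-[3-bromo-5-chloro-2-methoxy-6-(methoxymethoxy)-4-methylphenyl]-2-[(triethylsilyl)oxy]acetaldehyde | O=CC(O[Si](CC)(CC)CC)c1c(OC)c(Br)c(C)c(Cl)c1OCOC
F2 | step 7 | 6-{5-[3-bromo-5-chloro-2-methoxy-6-(methoxymethoxy)-4-methylphenyl]-4-hydroxy-3-(3-methylbut-2-en-1-yl)-2-oxo-5-[(triethylsilyl)oxy]pentyl}-2,2-dimethyl-4H-1,3-dioxin-4-one (diastereomer mixture) | CC1(C)OC(=O)C=C(CC(=O)C(CC=C(C)C)C(O)C(O[Si](CC)(CC)CC)c2c(OC)c(Br)c(C)c(Cl)c2OCOC)O1
F3 | step 8 | methyl 8-[3-bromo-5-chloro-2-methoxy-6-(methoxymethoxy)-4-methylphenyl]-6-(3-methylbut-2-en-1-yl)-3,5,7-trioxo-8-[(triethylsilyl)oxy]octanoate (diastereomer and tautomer mixture) | COC(=O)CC(=O)CC(=O)C(CC=C(C)C)C(=O)C(O[Si](CC)(CC)CC)c1c(OC)c(Br)c(C)c(Cl)c1OCOC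
F4 | step 8 | racemic methyl 2-{[3-bromo-5-chloro-2-methoxy-6-(methoxymethoxy)-4-methylphenyl][(triethylsilyl)oxy]methyl}-4,6-dihydroxy-3-(3-methylbut-2-en-1-yl)benzoate | COC(=O)c1c(O)cc(O)c(CC=C(C)C)c1C(O[Si](CC)(CC)CC)c1c(OC)c(Br)c(C)c(Cl)c1OCOC
F5 | step 8 | racemic methyl 2-{[3-bromo-5-chloro-2-methoxy-6-(methoxymethoxy)-4-methylphenyl][(triethylsilyl)oxy]methyl}-4,6-bis(methoxymethoxy)-3-(3-methylbut-2-en-1-yl)benzoate | COC(=O)c1c(OCOC)cc(OCOC)c(CC=C(C)C)c1C(O[Si](CC)(CC)CC)c1c(OC)c(Br)c(C)c(Cl)c1OCOC
F6 | step 13 | racemic {2-[[3-bromo-5-chloro-2-methoxy-6-(methoxymethoxy)-4-methylphenyl](hydroxy)methyl]-4,6-bis(methoxymethoxy)-3-(3-methylbut-2-en-1-yl)phenyl}methyl acetate | CC(=O)OCc1c(OCOC)cc(OCOC)c(CC=C(C)C)c1C(O)c1c(OC)c(Br)c(C)c(Cl)c1OCOC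
F7 | step 13 | {2-[3-bromo-5-chloro-2-methoxy-6-(methoxymethoxy)-4-methylbenzoyl]-4,6-bis(methoxymethoxy)-3-(3-methylbut-2-en-1-yl)phenyl}methyl acetate | CC(=O)OCc1c(OCOC)cc(OCOC)c(CC=C(C)C)c1C(=O)c1c(OC)c(Br)c(C)c(Cl)c1OCOC
F8 | step 13 | [3-bromo-5-chloro-2-methoxy-6-(methoxymethoxy)-4-methylphenyl][2-(hydroxymethyl)-3,5-bis(methoxymethoxy)-6-(3-methylbut-2-en-1-yl)phenyl]methanone | OCc1c(OCOC)cc(OCOC)c(CC=C(C)C)c1C(=O)c1c(OC)c(Br)c(C)c(Cl)c1OCOC
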